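**Plan**

- Retrosynthetic cuts: the C3–O ester bond (Mitsunobu, inversion); the oxirane C6–O bond, back to a C6 iodide with the C5 oxygen held in a 3,5-cyclic carbonate; the C5–O and C6–iodine bonds, back to the C5=C6 alkene of a C3 tert-butyl carbonate; and the C6–C7 bond, back to an enol triflate and but-3-yn-2-ol.
- Forward order: the carbocycle is bought as ketoisophorone, the four-carbon chain is joined by Sonogashira coupling and brought to the enone, the cyclic carbonate ring closes in the key step, the oxirane closes on methanolysis, and the myristate is joined last.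
- Enabling feature: on the six-membered carbocycle the C3 oxygen and C5 are 1,3-related (C3–C4–C5), so a carbonate on C3 reaches C5 through a six-membered ring only on its own face.
- Stereochemistry: C3 comes from Ru-catalysed asymmetric transfer hydrogenation (3S-β-ionone series); C5 is relayed from C3 by the tether; C6 follows from anti iodo-addition and inversion on oxirane closure; the final Mitsunobu inversion at C3 makes ester and oxirane trans.
- The side chain is held at the enone level in the key step so that C7=C8 is inert to electrophilic iodine and the C6 iodide is slow to ionise.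

Key step: step 9

Remark on numbering: ring and chain positions follow β-ionone numbering (C1 gem-dimethyl carbon, C3 carbinol carbon, C5 methyl-bearing carbon, C6 chain-bearing carbon, C7–C10 side chain). The descriptor at the carbinol carbon changes from R to S between the enone and the enol triflate, and from 3S to 3R between the tert-butyl carbonate and the iodocarbonate, only because CIP priorities change. The one real inversion is the last step.

Assumption: the sense of induction in step 1 follows the usual model for RuCl(TsDPEN)(arene) catalysts with the enone alkene in the place of the aryl group, so the (R,R) complex should give (R)-phorenol. The (S,S) complex would be used if the rotation of the product showed the opposite sense.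

**Route**

Step 1
Reactants: 1 ketoisophorone
Product: 2 (R)-phorenol [(4R)-4-hydroxy-2,6,6-trimethylcyclohex-2-en-1-one]
Conditions: RuCl[(R,R)-TsDPEN](p-cymene) (0.5 mol%), HCO2H/Et3N (5:2), CH2Cl2, 25 °C
Reagents that add atoms: none
Why: Noyori-type asymmetric transfer hydrogenation, known for this diketone, should reduce only the C4 carbonyl (flanked by CH= and CH2) because the C1 carbonyl is shielded by the quaternary carbon and the methylated alkene carbon, and the chiral ruthenium hydride sets the carbinol stereocentre (the later C3).

Step 2
Reactants: 2 (R)-phorenol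
Product: 3 (4R)-4-(tert-butyldimethylsilyloxy)-2,6,6-trimethylcyclohex-2-en-1-one
Conditions: TBSCl, imidazole, DMF, rt
Reagents that add atoms: tert-butyldimethylsilyl chloride, SMILES CC(C)(C)[Si](C)(C)Cl
Why: Standard imidazole-mediated silylation of a secondary alcohol gives a TBS ether that should withstand the hydride, palladium and oxidation steps that follow, and no stereocentre is touched.

Step 3
Reactants: 3 (4R)-4-(tert-butyldimethylsilyloxy)-2,6,6-trimethylcyclohex-2-en-1-one
Product: 5 (4S)-4-(tert-butyldimethylsilyloxy)-2,6,6-trimethylcyclohex-1-en-1-yl trifluoromethanesulfonate, via lithium enolate 4 (not isolated)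
Conditions: LiBH(s-Bu)3 (L-Selectride, 1.1 equiv), THF, −78 °C; then PhNTf2, −78 °C → 0 °C
Reagents that add atoms: N-phenylbis(trifluoromethanesulfonimide), SMILES O=S(=O)(N(c1ccccc1)S(=O)(=O)C(F)(F)F)C(F)(F)F
Why: Conjugate reduction of an α-methyl, β-unsubstituted cyclohexenone by the bulky trialkylborohydride (1,2-attack at the doubly flanked carbonyl is disfavoured) gives the tetrasubstituted enolate regiospecifically, and PhNTf2 traps it on oxygen (conjugate reduction–enolate triflation, as practised on carvone-type enones) without touching the carbinol centre.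

Step 4
Reactants: 5 (4S)-4-(tert-butyldimethylsilyloxy)-2,6,6-trimethylcyclohex-1-en-1-yl trifluoromethanesulfonate; 6 but-3-yn-2-ol (racemic)
Product: 7 4-[(4S)-4-(tert-butyldimethylsilyloxy)-2,6,6-trimethylcyclohex-1-en-1-yl]but-3-yn-2-ol (both epimers at the side-chain carbinol carbon)
Conditions: Pd(PPh3)4 (5 mol%), CuI (10 mol%), Et3N, DMF, 50 °C
Reagents that add atoms: none
Why: Sonogashira coupling of an alkenyl triflate with a terminal alkyne tolerates the free propargylic hydroxyl and the silyl ether and is established for 2,6,6-trimethylcyclohexenyl triflates; the racemic alkynol suffices because its carbinol carbon becomes the ketone in step 6.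

Step 5
Reactants: 7 4-[(4S)-4-(tert-butyldimethylsilyloxy)-2,6,6-trimethylcyclohex-1-en-1-yl]but-3-yn-2-ol
Product: 8 (E)-4-[(4S)-4-(tert-butyldimethylsilyloxy)-2,6,6-trimethylcyclohex-1-en-1-yl]but-3-en-2-ol (both epimers at the side-chain carbinol carbon)
Conditions: NaAlH2(OCH2CH2OMe)2 (Red-Al), THF, 0 °C → rt; aq. potassium sodium tartrate work-up
Reagents that add atoms: none
Why: Alkoxide-directed trans-hydroalumination of the propargylic alcohol followed by protonolysis at work-up (Red-Al reduction of propargylic alcohols) should give the E alkene only, with the ring alkene and the silyl ether inert.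

Step 6
Reactants: 8 (E)-4-[(4S)-4-(tert-butyldimethylsilyloxy)-2,6,6-trimethylcyclohex-1-en-1-yl]but-3-en-2-ol
Product: 9 (3S)-3-(tert-butyldimethylsilyloxy)-β-ionone [(E)-4-[(4S)-4-(tert-butyldimethylsilyloxy)-2,6,6-trimethylcyclohex-1-en-1-yl]but-3-en-2-one]
Conditions: MnO2 (activated, excess), CH2Cl2, rt
Reagents that add atoms: none
Why: Allylic oxidation with activated MnO2 converts the secondary dienylic alcohol into the conjugated ketone without touching the silyl ether and removes the side-chain stereocentre.

Step 7
Reactants: 9 (3S)-3-(tert-butyldimethylsilyloxy)-β-ionone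
Product: 10 (3S)-3-hydroxy-β-ionone [(E)-4-[(4S)-4-hydroxy-2,6,6-trimethylcyclohex-1-en-1-yl]but-3-en-2-one]
Conditions: Bu4NF, THF, 0 °C → rt
Reagents that add atoms: none
Why: Fluoride-induced desilylation of the secondary TBS ether should leave the hindered dienone and the configuration at C3 unaffected.

Step 8
Reactants: 10 (3S)-3-hydroxy-β-ionone; 11 di-tert-butyl dicarbonate
Product: 12 (3S)-3-(tert-butoxycarbonyloxy)-β-ionone [tert-butyl (1S)-3,5,5-trimethyl-4-[(E)-3-oxobut-1-en-1-yl]cyclohex-3-en-1-yl carbonate]
Conditions: DMAP (0.3 equiv), MeCN, rt
Reagents that add atoms: none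
Why: DMAP-catalysed O-acylation of the secondary alcohol with the dicarbonate gives the mixed tert-butyl carbonate under conditions that do not enolise the methyl ketone, with retention at C3.

Step 9
Reactants: 12 (3S)-3-(tert-butoxycarbonyloxy)-β-ionone
Product: 13 bridged iodocarbonate (E)-4-[(1R,5R,6R)-6-iodo-5,7,7-trimethyl-3-oxo-2,4-dioxabicyclo[3.3.1]nonan-6-yl]but-3-en-2-one (3R,5R,6R in β-ionone numbering; carbonate spanning C3 and C5 on one face, iodine on C6 on the other)
Conditions: IBr (1.5 equiv, 1.0 mol/L solution in CH2Cl2), PhMe, −85 °C → −40 °C; cold aq. Na2S2O3/NaHCO3; crude product used at once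
Reagents that add atoms: iodine monobromide, SMILES IBr
Why: Proposed new method: IBr transfers electrophilic iodine reversibly to the twisted, electron-rich ring alkene C5=C6 (the site that peracids also choose in β-ionones), the iodonium ion on the face away from the pseudoaxial C3 carbonate is opened at C5 by the carbonate carbonyl oxygen, and the tert-butyl group then leaves as tert-butyl bromide; the closest known reaction type is the IBr-induced iodocarbonate cyclisation of homoallylic tert-butyl carbonates, shown on less substituted alkenes but not on a tetrasubstituted ring alkene of a dienone that must give a tertiary allylic iodide. The single new ring, the six-membered cyclic carbonate spanning C3 and C5 (a 2,4-dioxabicyclo[3.3.1]nonan-3-one together with the carbocycle), closes in the 6-exo mode. The C5 stereocentre is controlled by the C3 stereocentre through the tether, since the carbonate oxygen can reach C5 only on its own ring face, and the C6 stereocentre by the anti opening of the iodonium ion, which leaves iodine trans to the new C5–O bond. The step needs regioselectivity for C5 over C6 and site selectivity for the ring alkene over the C7=C8 alkene: 6-exo against 7-endo closure and the poor cation-stabilising ability of C6, which is linked through C7=C8 to the ketone, should secure the first, and the electron-poor character of the enone alkene the second. Loss of hydrogen iodide from the product is not possible because C1 and C5 carry no hydrogen, which is why the tertiary iodide can be carried on as crude material.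

Step 10
Reactants: 13 bridged iodocarbonate
Product: 15 (3R,5R,6S)-5,6-epoxy-3-hydroxy-5,6-dihydro-β-ionone (cis epoxy alcohol), via iodo diol 14 (not isolated)
Conditions: K2CO3 (3 equiv), MeOH, 0 °C → rt
Reagents that add atoms: none
Why: Base-induced methanolysis of the cyclic carbonate followed by Williamson-type oxirane closure is the established fate of iodocarbonates in K2CO3/MeOH: the C5 alkoxide displaces the antiperiplanar C6 iodide from the rear, so C6 is inverted, C5 is retained and the oxirane should end up on the same face as the C3 hydroxyl.

Step 11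
Reactants: 15 (3R,5R,6S)-5,6-epoxy-3-hydroxy-5,6-dihydro-β-ionone; 16 myristic acid
Product: 17 (3S,5R,6S)-5,6-epoxy-5,6-dihydro-β-ionon-3-yl tetradecanoate [(E)-4-[(1S,4S,6R)-2,2,6-trimethyl-4-(tetradecanoyloxy)-7-oxabicyclo[4.1.0]heptan-1-yl]but-3-en-2-one], the target
Conditions: PPh3, DIAD, THF, 0 °C → rt
Reagents that add atoms: none
Why: In the Mitsunobu esterification the carboxylate displaces the C3 oxyphosphonium group in an SN2 reaction with inversion, which turns the cis epoxy alcohol into the trans ester (a tactic precedented for 3-hydroxy-5,6-epoxycyclohexane end groups), while the oxirane oxygen, being cis to the leaving group, cannot take part and the enone is inert.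

**Compound list**

1 | ketoisophorone (2,6,6-trimethylcyclohex-2-ene-1,4-dione) | CC1=CC(=O)CC(C)(C)C1=O | starting material
2 | (R)-phorenol, (4R)-4-hydroxy-2,6,6-trimethylcyclohex-2-en-1-one | O[C@@H]1CC(C)(C)C(=O)C(C)=C1 | intermediate
3 | (4R)-4-(tert-butyldimethylsilyloxy)-2,6,6-trimethylcyclohex-2-en-1-one | CC(C)(C)[Si](C)(C)O[C@@H]1CC(C)(C)C(=O)C(C)=C1 | intermediate
4 | lithium (4S)-4-(tert-butyldimethylsilyloxy)-2,6,6-trimethylcyclohex-1-en-1-olate (lithium enolate) | [Li+].CC(C)(C)[Si](C)(C)O[C@@H]1CC(C)(C)C([O-])=C(C)C1 | intermediate
5 | (4S)-4-(tert-butyldimethylsilyloxy)-2,6,6-trimethylcyclohex-1-en-1-yl trifluoromethanesulfonate | CC(C)(C)[Si](C)(C)O[C@@H]1CC(C)(C)C(OS(=O)(=O)C(F)(F)F)=C(C)C1 | intermediate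
6 | but-3-yn-2-ol (racemic) | CC(O)C#C | starting material
7 | 4-[(4S)-4-(tert-butyldimethylsilyloxy)-2,6,6-trimethylcyclohex-1-en-1-yl]but-3-yn-2-ol (both epimers at the side-chain carbinol carbon) | CC(C)(C)[Si](C)(C)O[C@@H]1CC(C)(C)C(C#CC(C)O)=C(C)C1 | intermediate
8 | (E)-4-[(4S)-4-(tert-butyldimethylsilyloxy)-2,6,6-trimethylcyclohex-1-en-1-yl]but-3-en-2-ol (both epimers at the side-chain carbinol carbon) | CC(C)(C)[Si](C)(C)O[C@@H]1CC(C)(C)C(/C=C/C(C)O)=C(C)C1 | intermediate
9 | (3S)-3-(tert-butyldimethylsilyloxy)-β-ionone | CC(C)(C)[Si](C)(C)O[C@@H]1CC(C)(C)C(/C=C/C(C)=O)=C(C)C1 | intermediate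
10 | (3S)-3-hydroxy-β-ionone | O[C@@H]1CC(C)(C)C(/C=C/C(C)=O)=C(C)C1 | intermediate
11 | di-tert-butyl dicarbonate | CC(C)(C)OC(=O)OC(=O)OC(C)(C)C | starting material
12 | (3S)-3-(tert-butoxycarbonyloxy)-β-ionone | CC(C)(C)OC(=O)O[C@@H]1CC(C)(C)C(/C=C/C(C)=O)=C(C)C1 | intermediate
13 | bridged iodocarbonate, (E)-4-[(1R,5R,6R)-6-iodo-5,7,7-trimethyl-3-oxo-2,4-dioxabicyclo[3.3.1]nonan-6-yl]but-3-en-2-one | O=C1O[C@@H]2CC(C)(C)[C@](I)(/C=C/C(C)=O)[C@](C)(O1)C2 | intermediate
14 | iodo diol, (3R,5R,6R)-3,5-dihydroxy-6-iodo-5,6-dihydro-β-ionone | O[C@@H]1CC(C)(C)[C@](I)(/C=C/C(C)=O)[C@](C)(O)C1 | intermediate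
15 | cis epoxy alcohol, (3R,5R,6S)-5,6-epoxy-3-hydroxy-5,6-dihydro-β-ionone | O[C@@H]1CC(C)(C)[C@]2(/C=C/C(C)=O)O[C@]2(C)C1 | intermediate
16 | myristic acid (tetradecanoic acid) | CCCCCCCCCCCCCC(=O)O | starting material
17 | (3S,5R,6S)-5,6-epoxy-5,6-dihydro-β-ionon-3-yl tetradecanoate | CCCCCCCCCCCCCC(=O)O[C@H]1CC(C)(C)[C@]2(/C=C/C(C)=O)O[C@]2(C)C1 | target

**Totals**

Total step count: 11. Longest linear sequence: 11 steps (from 1 to 17).

**Steps most likely to fail**

1. Step 9 (the step labelled as a proposed new method). The hindered tetrasubstituted alkene may engage IBr too slowly at low temperature. The iodonium ion may be captured by bromide or lose an allylic proton before the carbonate attacks. The tertiary iodide may also collapse back to the alkene during the reductive quench. The fallback uses known chemistry, sets out from 10 and comes back at 15. It is a hydroxyl-directed epoxidation with t-BuOOH and catalytic VO(acac)2 in toluene at 0 °C → rt. The homoallylic C3 hydroxyl binds vanadium and delivers the peroxide oxygen to its own face of C5=C6, as is established for cyclohex-3-enols, and the electron-poor enone alkene should not be attacked. This detour makes no compound outside the list (F0).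

2. Step 10. Oxirane closure may be outrun by transannular displacement of the C6 iodide by the C3 alkoxide (1,4-ether formation). Other competing processes are conjugate addition of methoxide at C7 followed by cyclopropane closure, and attack at iodine with regeneration of the alkene.

3. Step 11. The activated alcohol may eliminate to a ring alkene, or displacement may be sluggish because the fatty acid is a weak pronucleophile. The fallback sets out from 15 and comes back at 17, separating inversion from acylation. Mitsunobu reaction with the more acidic 4-nitrobenzoic acid (PPh3, DIAD, THF) should give (3S,5R,6S)-5,6-epoxy-5,6-dihydro-β-ionon-3-yl 4-nitrobenzoate F1. Methanolysis (K2CO3, MeOH, 0 °C) frees the trans epoxy alcohol (3S,5R,6S)-5,6-epoxy-3-hydroxy-5,6-dihydro-β-ionone F2. Steglich esterification with 16 (EDC·HCl, DMAP, CH2Cl2) then gives 17 with retention.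

Further compounds
F0 | step 9 | none | none
F1 | step 11 | (3S,5R,6S)-5,6-epoxy-5,6-dihydro-β-ionon-3-yl 4-nitrobenzoate | O=C(O[C@H]1CC(C)(C)[C@]2(/C=C/C(C)=O)O[C@]2(C)C1)c1ccc(cc1)[N+](=O)[O-]
F2 | step 11 | (3S,5R,6S)-5,6-epoxy-3-hydroxy-5,6-dihydro-β-ionone | O[C@H]1CC(C)(C)[C@]2(/C=C/C(C)=O)O[C@]2(C)C1
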